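**Retrosynthetic overview**

1. Feature: ring B is a resorcinol with a free OH on C2' and OMe on C4', ortho and para to C1'. C1 and C3 of a 1-silyloxy-1,3-dimethoxybutadiene carry exactly these oxygens, so ring B can be grown on an alkyne whose two carbons become C1' and C6'.
2. Last disconnection: 3-OH and 5-OH, the two oxygens flanking the C4 carbonyl of ring C, are unmasked together from a 3-O-benzyl/5-O-methyl precursor.
3. Key disconnection: bonds C1'–C2' and C5'–C6' of ring B, by (4+2) cycloaddition and aromatisation of 3-benzyloxy-2-ethynyl-5,7,8-trimethoxychromone with the Brassard diene.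
4. The ethynylchromone comes from the 2-iodochromone (Sonogashira), this from C2 zincation of the 3-benzyloxychromone, and this from 2-hydroxy-3,4,6-trimethoxyacetophenone, made from 1,2,3,5-tetramethoxybenzene.
5. Ring order: ring A is bought, ring C is closed in step 2, ring B is formed in step 9.

Key step: step 9

Remark: the epoxide of step 3 and the cycloadduct of step 9 are racemic and lose their stereocentres in the same flask; the C1=C2 geometry of the diene is left undefined because that carbon becomes aromatic C2'.

**Step 1**
Reactants: 1 1,2,3,5-tetramethoxybenzene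
Product: 2 1-(2-hydroxy-3,4,6-trimethoxyphenyl)ethan-1-one
Conditions: AcCl, AlCl3 (2.5 equiv), Et2O, 0 °C to rt; then ice-cold 2 M HCl
Reagents that add atoms: acetyl chloride, CC(Cl)=O
Why: Friedel–Crafts acylation at one of the two equivalent free positions is followed in the same flask by AlCl3-chelate-controlled cleavage of the ortho methoxy group that is buttressed by its neighbouring methoxy, the known outcome for 2,3,4,6-tetramethoxyacetophenones, which places the phenol next to the future C8 methoxy group.

**Step 2**
Reactants: 2 1-(2-hydroxy-3,4,6-trimethoxyphenyl)ethan-1-one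
Product: 4 5,7,8-trimethoxy-4H-chromen-4-one, via enaminone 3 (not isolated)
Conditions: Me2NCH(OMe)2, toluene, 100 °C; concentrate; then conc. HCl, CH2Cl2, 40 °C
Reagents that add atoms: N,N-dimethylformamide dimethyl acetal, COC(OC)N(C)C
Why: Amide-acetal condensation on the methyl ketone gives the enaminone, and acid-promoted conjugate addition of the phenol with loss of dimethylamine closes ring C, the standard enaminone synthesis of 2,3-unsubstituted chromones.

**Step 3**
Reactants: 4 5,7,8-trimethoxy-4H-chromen-4-one
Product: 6 3-hydroxy-5,7,8-trimethoxy-4H-chromen-4-one, via chromone 2,3-epoxide 5 (not isolated)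
Conditions: dimethyldioxirane (acetone solution), CH2Cl2, 0 °C to rt; then TsOH·H2O (cat.), CH2Cl2, rt
Reagents that add atoms: dimethyldioxirane, CC1(C)OO1
Why: Dioxirane epoxidation of the enol-ether-like C2=C3 bond of a chromone gives the racemic cis-fused epoxide, which opens under acid at C2 (oxocarbenium stabilised by O1) and loses H3 to give the 3-hydroxychromone, so no stereocentre remains.

**Step 4**
Reactants: 6 3-hydroxy-5,7,8-trimethoxy-4H-chromen-4-one
Product: 7 3-(benzyloxy)-5,7,8-trimethoxy-4H-chromen-4-one
Conditions: BnBr, K2CO3, DMF, rt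
Reagents that add atoms: benzyl bromide, BrCc1ccccc1
Why: Williamson O-alkylation of the acidic enolic 3-hydroxyl, the only free OH in the molecule.

**Step 5**
Reactants: 7 3-(benzyloxy)-5,7,8-trimethoxy-4H-chromen-4-one
Product: 9 3-(benzyloxy)-2-iodo-5,7,8-trimethoxy-4H-chromen-4-one, via chromen-2-ylzinc chloride 8 (not isolated)
Conditions: TMPZnCl·LiCl (TMP = 2,2,6,6-tetramethylpiperidin-1-yl), THF, 25 °C; then I2, THF, 0 °C
Reagents that add atoms: iodine, II
Why: Directed zincation of a chromone with a hindered TMP zinc amide removes the only pyranone C–H left, at C2 (vinylic, next to O1 and the benzyloxy oxygen), without addition to the carbonyl, and iodinolysis of the C–Zn bond gives the iodide.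

**Step 6**
Reactants: 9 3-(benzyloxy)-2-iodo-5,7,8-trimethoxy-4H-chromen-4-one; 10 trimethylsilylacetylene
Product: 11 3-(benzyloxy)-5,7,8-trimethoxy-2-[(trimethylsilyl)ethynyl]-4H-chromen-4-one
Conditions: PdCl2(PPh3)2 (cat.), CuI (cat.), Et3N, THF, rt
Reagents that add atoms: none
Why: Sonogashira coupling; the 2-iodochromone is a vinylogous acyl iodide that should undergo oxidative addition readily, and a tertiary amine base avoids addition–elimination at C2.

**Step 7**
Reactants: 11 3-(benzyloxy)-5,7,8-trimethoxy-2-[(trimethylsilyl)ethynyl]-4H-chromen-4-one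
Product: 12 3-(benzyloxy)-2-ethynyl-5,7,8-trimethoxy-4H-chromen-4-one
Conditions: Bu4NF, AcOH (1:1), THF, −20 to 0 °C
Reagents that add atoms: none
Why: Fluoride-induced protodesilylation of the alkynylsilane, buffered with acetic acid so that no basic nucleophile remains to add to the activated terminal alkyne.

**Step 8**
Reactants: 13 methyl (E)-3-methoxybut-2-enoate
Product: 15 [(1,3-dimethoxybuta-1,3-dien-1-yl)oxy]trimethylsilane, via lithium dienolate 14 (not isolated)
Conditions: LiN(iPr)2, THF, −78 °C; then Me3SiCl, −78 °C to rt; distillation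
Reagents that add atoms: chlorotrimethylsilane, C[Si](C)(C)Cl
Why: γ-Deprotonation of the vinylogous ester and O-silylation of the extended enolate, the standard preparation of this Brassard diene.

**Step 9**
Reactants: 12 3-(benzyloxy)-2-ethynyl-5,7,8-trimethoxy-4H-chromen-4-one; 15 [(1,3-dimethoxybuta-1,3-dien-1-yl)oxy]trimethylsilane
Product: 18 3-(benzyloxy)-2-(2-hydroxy-4-methoxyphenyl)-5,7,8-trimethoxy-4H-chromen-4-one, via cyclohexadiene cycloadduct 16 (not isolated), via aryl trimethylsilyl ether 17 (not isolated)
Conditions: 15 (3 equiv), toluene, 110 °C, sealed tube; then 1 M HCl, THF, rt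
Reagents that add atoms: none
Why: Proposed new method: the ketene-acetal diene 15 should add to the alkyne of 12 in an asynchronous normal-electron-demand (4+2) cycloaddition, its CH2 terminus bonding to the terminal alkyne carbon, which is the vinylogous (1,6-) acceptor position of the C4 carbonyl through C2=C3, and its acetal carbon bonding to the alkyne carbon on C2, to give the 1,4-cyclohexadiene 16; acid then expels methanol from the mixed silyl methyl ketal carbon with loss of a ring CH2 proton to give aryl silyl ether 17, which is hydrolysed to phenol 18. The closest known reaction type is the Diels–Alder/aromatisation of Brassard-type 1-silyloxy-1,3-dialkoxybutadienes with alkynyl ketones and alkynoates, which delivers resorcinol monomethyl ethers; a 2-alkynylchromone, a vinylogous alkynyl ketone, has not been shown as the dienophile. Ring B is closed by intermolecular (4+2) annulation, the bonds C5'–C6' and C1'–C2' both forming in this operation from the four diene carbons and the two alkyne carbons, so no tethered ring closure is involved. No stereocentre is created in 18, since the single ketal centre of racemic 16 is erased on aromatisation. The step needs regioselectivity (oxygen at C2' ortho and methoxy at C4' para to C1'), which the pairing of the nucleophilic diene terminus with the electrophilic terminal alkyne carbon should secure, and chemoselectivity for the alkyne over the chromone C2=C3 bond, which is tetrasubstituted and carries two oxygen donors. Whether 16 loses methanol directly or is first desilylated to the dienone tautomer, both paths should end in the free 2'-phenol, because ionisation of the C–OSi bond is the least favourable.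

**Step 10**
Reactants: 18 3-(benzyloxy)-2-(2-hydroxy-4-methoxyphenyl)-5,7,8-trimethoxy-4H-chromen-4-one
Product: 19 3,5-dihydroxy-2-(2-hydroxy-4-methoxyphenyl)-7,8-dimethoxy-4H-chromen-4-one (3,5,2'-trihydroxy-7,8,4'-trimethoxyflavone)
Conditions: BCl3 (excess), C6HMe5, CH2Cl2, −78 °C to rt; then MeOH, aq. NaHCO3
Reagents that add atoms: none
Why: Lewis-acid ether cleavage: BCl3 removes the benzyl group and, through the six-membered boron chelate with the C4 carbonyl, the peri 5-O-methyl group, while the non-chelated 7-, 8- and 4'-methyl ethers should survive and pentamethylbenzene traps the benzyl cation before it can C-benzylate the electron-rich rings.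

**Compound list**

1 | 1,2,3,5-tetramethoxybenzene | COc1cc(OC)c(OC)c(OC)c1 | starting material
2 | 1-(2-hydroxy-3,4,6-trimethoxyphenyl)ethan-1-one | CC(=O)c1c(O)c(OC)c(OC)cc1OC | intermediate
3 | (E)-3-(dimethylamino)-1-(2-hydroxy-3,4,6-trimethoxyphenyl)prop-2-en-1-one | CN(C)/C=C/C(=O)c1c(O)c(OC)c(OC)cc1OC | intermediate
4 | 5,7,8-trimethoxy-4H-chromen-4-one | O=c1ccoc2c(OC)c(OC)cc(OC)c12 | intermediate
5 | 2,3-epoxy-5,7,8-trimethoxychroman-4-one (cis-fused, racemic; one enantiomer drawn) | O=C1[C@H]2O[C@H]2Oc2c(OC)c(OC)cc(OC)c12 | intermediate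
6 | 3-hydroxy-5,7,8-trimethoxy-4H-chromen-4-one | O=c1c(O)coc2c(OC)c(OC)cc(OC)c12 | intermediate
7 | 3-(benzyloxy)-5,7,8-trimethoxy-4H-chromen-4-one | O=c1c(OCc2ccccc2)coc2c(OC)c(OC)cc(OC)c12 | intermediate
8 | [3-(benzyloxy)-5,7,8-trimethoxy-4-oxo-4H-chromen-2-yl]zinc chloride | O=c1c(OCc2ccccc2)c([Zn]Cl)oc2c(OC)c(OC)cc(OC)c12 | intermediate
9 | 3-(benzyloxy)-2-iodo-5,7,8-trimethoxy-4H-chromen-4-one | O=c1c(OCc2ccccc2)c(I)oc2c(OC)c(OC)cc(OC)c12 | intermediate
10 | trimethylsilylacetylene | C#C[Si](C)(C)C | starting material
11 | 3-(benzyloxy)-5,7,8-trimethoxy-2-[(trimethylsilyl)ethynyl]-4H-chromen-4-one | O=c1c(OCc2ccccc2)c(C#C[Si](C)(C)C)oc2c(OC)c(OC)cc(OC)c12 | intermediate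
12 | 3-(benzyloxy)-2-ethynyl-5,7,8-trimethoxy-4H-chromen-4-one | C#Cc1oc2c(OC)c(OC)cc(OC)c2c(=O)c1OCc1ccccc1 | intermediate
13 | methyl (E)-3-methoxybut-2-enoate | CO/C(C)=C/C(=O)OC | starting material
14 | lithium 1,3-dimethoxybuta-1,3-dien-1-olate | [Li+].[O-]C(OC)=CC(OC)=C | intermediate
15 | [(1,3-dimethoxybuta-1,3-dien-1-yl)oxy]trimethylsilane (C1=C2 geometry undefined) | C=C(OC)C=C(OC)O[Si](C)(C)C | intermediate
16 | 3-(benzyloxy)-2-[4,6-dimethoxy-6-(trimethylsilyloxy)cyclohexa-1,4-dien-1-yl]-5,7,8-trimethoxy-4H-chromen-4-one (racemic) | COC1=CC(OC)(O[Si](C)(C)C)C(=CC1)c1oc2c(OC)c(OC)cc(OC)c2c(=O)c1OCc1ccccc1 | intermediate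
17 | 3-(benzyloxy)-5,7,8-trimethoxy-2-[4-methoxy-2-(trimethylsilyloxy)phenyl]-4H-chromen-4-one | COc1ccc(-c2oc3c(OC)c(OC)cc(OC)c3c(=O)c2OCc2ccccc2)c(O[Si](C)(C)C)c1 | intermediate
18 | 3-(benzyloxy)-2-(2-hydroxy-4-methoxyphenyl)-5,7,8-trimethoxy-4H-chromen-4-one | COc1ccc(-c2oc3c(OC)c(OC)cc(OC)c3c(=O)c2OCc2ccccc2)c(O)c1 | intermediate
19 | 3,5,2'-trihydroxy-7,8,4'-trimethoxyflavone | COc1ccc(-c2oc3c(OC)c(OC)cc(O)c3c(=O)c2O)c(O)c1 | target

**Step count and risks**

Total step count: 10. Longest linear sequence: 9 steps (steps 1 to 7, 9 and 10); the diene is made in one step (step 8).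

Steps most likely to fail:

- **Step 9 (proposed new method).** The alkyne may be too weak a dienophile, so that thermal decay of the diene outruns cycloaddition. Addition may also stop at the open-chain conjugate adduct, or aromatisation may proceed by loss of silanol and leave a 2'-methyl ether. The fallback attaches a finished ring B by known cross-coupling and sets out from 7. Commercial 2-bromo-5-methoxyphenol is protected (MOMCl, iPr2NEt, CH2Cl2) as 1-bromo-4-methoxy-2-(methoxymethoxy)benzene F1. Compound 7 is zincated as in step 5 to give 8, which undergoes Negishi coupling with F1 (Pd(OAc)2, SPhos, THF, 50 °C) to give 3-(benzyloxy)-5,7,8-trimethoxy-2-[4-methoxy-2-(methoxymethoxy)phenyl]-4H-chromen-4-one F2. HCl in MeOH at 40 °C removes the acetal and the fallback comes back to the route at 18.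

- **Step 3.** The electrophilic oxidant may attack the electron-rich trimethoxyarene, or the labile epoxide may be opened by water to ring-cleaved products instead of rearranging. The fallback sets out from 4 and uses nucleophilic rather than electrophilic oxygenation. PhI(OAc)2 with KOH in MeOH (0 °C to rt; methoxide addition at C2 and oxidation of the resulting enolate) should give cis-2,4,4,5,7,8-hexamethoxychroman-3-ol F3 (racemic). Conc. HCl in acetone then hydrolyses the acetal and eliminates methanol, and the fallback comes back to the route at 6.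

- **Step 7.** Once the alkyne is unmasked, fluoride, acetate or adventitious hydroxide may add to its activated terminus, or the terminal alkyne may oligomerise on concentration. The fallback sets out from 9 and avoids the silyl alkyne altogether. Stille coupling with tributyl(ethynyl)stannane (Pd(PPh3)4, toluene, 80 °C, neutral conditions) should deliver the terminal alkyne directly, and the fallback comes back to the route at 12.

**Further compounds**

F1 | step 9 | 1-bromo-4-methoxy-2-(methoxymethoxy)benzene | COCOc1cc(OC)ccc1Br
F2 | step 9 | 3-(benzyloxy)-5,7,8-trimethoxy-2-[4-methoxy-2-(methoxymethoxy)phenyl]-4H-chromen-4-one | COCOc1cc(OC)ccc1-c1oc2c(OC)c(OC)cc(OC)c2c(=O)c1OCc1ccccc1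
F3 | step 3 | cis-2,4,4,5,7,8-hexamethoxychroman-3-ol (racemic; one enantiomer drawn) | CO[C@H]1Oc2c(OC)c(OC)cc(OC)c2C(OC)(OC)[C@H]1O
F0 | step 7 | none | none
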